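**Plan**
1. Cuts, in retrosynthetic order: the three O–CH3 bonds and the two Ar–CHO bonds. A C3 ketone is then put back, and C4–C1′ is cut to give a C3=C4 enol silane and a 2,4,6-trimethoxybenzylic cation. The enol silane goes back to a C4=C5 enone.
2. Enabling feature: in the seven-membered ring (C1, C5–C10) the tertiary carbinol C10 is bonded to the ring-fusion methine C1. In the cyclopentane (C1–C5) the methyl-bearing C4 is bonded to the other fusion atom C5. The array C10(OH)(CH3)–C1(H)–C5=C4(CH3)–C3=O is what a 4-methyl cross-conjugated decalin dienone delivers on irradiation in aqueous acid.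
3. C1–C5 and C10–O are therefore cut and C5–C10 is re-joined. The 5/7 enone goes back to eudesma-1,4,11-trien-3-one, then to (+)-α-cyperone, then (C1–C10 and C4=C5, Robinson annulation) to (+)-dihydrocarvone and ethyl vinyl ketone.
4. Forward ring order: bought cyclohexane, then decalin. In one photochemical event the cyclohexane takes up C1 to become the cycloheptane while the dienone ring contracts to the cyclopentenone. The arene side chain is then joined at C4, C3 is deoxygenated, and the arene is formylated and deprotected.
5. Stereochemistry: C7 is bought. The decalin quaternary carbon is set by a chiral amine and relayed to C1 and C10 in the key step. C5 (dissolving metal), C4 and C1′ (alkylation) follow by substrate control.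

Key step: step 5

Remark (numbering): guaiane numbering is used. C1 and C5 are the ring-fusion CH groups (C1 next to carbinol C10), C2 and C3 are CH2, C4 is quaternary, C6 is CH2, C7 bears isopropenyl, C8 and C9 are CH2, and C1′ is the benzylic CH. The β face carries 10-CH3, the isopropenyl group, H-5 and the C4 side chain. The α face carries 10-OH, H-1, H-7 and 4-CH3. The target is (1R,4S,5S,7R,10R,1′R).
Remark (assumption): commercial 1 is a mixture of C2 epimers, and both converge in step 2. The C3 carbinol centre of 20 and 21 is drawn as the expected 3β epimer and is erased in step 13.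

**Step 1**
Reactants: 1 (+)-dihydrocarvone; 2 (R)-1-phenylethylamine
Product: 3 (R)-1-phenylethyl ketimine of dihydrocarvone
Conditions: TsOH (cat.), toluene, Dean–Stark, reflux
Reagents that add atoms: none
Why: Acid-catalysed ketimine condensation with azeotropic removal of water; the labile C2 centre is erased in the enamine tautomer used next and C5 of 1 (the later C7) is untouched.

**Step 2**
Reactants: 3 ketimine; 4 ethyl vinyl ketone
Product: 6 (2S,5R)-2-methyl-2-(3-oxopentyl)-5-(prop-1-en-2-yl)cyclohexan-1-one, via Michael adduct imine 5 (not isolated)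
Conditions: THF, 40 °C; then 10% aq AcOH, rt
Reagents that add atoms: water, O
Why: Chiral-imine (secondary enamine) asymmetric Michael addition: the more substituted enamine tautomer adds through a compact aza-ene-like transition state on the face left open by the phenyl group of the (R)-auxiliary, which should set the quaternary carbon (S), methyl cis to isopropenyl, against the intrinsic bias of the ring, and mild acid then hydrolyses 5.

**Step 3**
Reactants: 6 diketone
Product: 7 (+)-α-cyperone (eudesma-4,11-dien-3-one; 10β-CH3; 7β-isopropenyl)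
Conditions: NaOMe (cat.), MeOH, rt to 50 °C
Reagents that add atoms: none
Why: Intramolecular aldol condensation, 6-(enolendo)-exo-trig, completing the Robinson annulation; no stereocentre is formed or touched.

**Step 4**
Reactants: 7 (+)-α-cyperone
Product: 8 eudesma-1,4,11-trien-3-one (1,2-dehydro-α-cyperone)
Conditions: DDQ (1.5 equiv), dioxane, reflux
Reagents that add atoms: none
Why: DDQ dehydrogenation of a 4-en-3-one under neutral conditions proceeds through the kinetic 2,4-dienol with hydride loss from C1 and should give the cross-conjugated 1,4-dien-3-one, as in the steroid series, leaving the isopropenyl group alone.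

**Step 5**
Reactants: 8 eudesma-1,4,11-trien-3-one
Product: 10 (1R,7R,10R)-10-hydroxyguaia-4,11-dien-3-one (1α-H; 10α-OH; 10β-CH3), via cyclopropyl oxyallyl zwitterion 9 (not isolated)
Conditions: hν (medium-pressure Hg lamp, Pyrex), AcOH–H2O 1:1, Ar, 15–20 °C, stopped when 8 is consumed
Reagents that add atoms: water, O
Why: n→π* excitation and intersystem crossing of the cross-conjugated dienone lead to C1–C5 (β,β′) bonding and, after demotion, to zwitterion 9, which is O-protonated in the acidic medium to a cyclopropylcarbinyl (hydroxyallyl) cation. Water then attacks C10 from the rear of the C5–C10 bond, which breaks, so that C1 is inserted between C10 and C5: the six-membered ring C5–C10 becomes the seven-membered ring and the dienone ring contracts to the cyclopentenone (type A cyclohexadienone photorearrangement in protic acid, the santonin to isophotosantonic lactone type). The only closure is the three-membered bridging of C1 to C5 across C10, possible in one sense only because C6 and C9 must stay cis on the cyclopropane, so the C10 configuration of 8 fixes H-1 as α. C10 is set by inversion (CH3 stays β, OH enters α), so both new stereocentres are relayed from the decalin quaternary carbon. The step needs opening of C5–C10 and not C1–C10, secured by the C4 methyl group that localises the positive charge at C4 next to C5, and it needs capture by water faster than the 1,4-shift to the lumiketone, secured by the aqueous acid. The remote isopropenyl group does not absorb at these wavelengths and should not be protonated by aqueous acetic acid at this temperature.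

**Step 6**
Reactants: 10 hydroxy enone
Product: 11 10α-(triethylsilyloxy)guaia-4,11-dien-3-one
Conditions: TESOTf, 2,6-lutidine, CH2Cl2, −78 to 0 °C
Reagents that add atoms: triethylsilyl triflate, CC[Si](CC)(CC)OS(=O)(=O)C(F)(F)F
Why: Silyl triflate protection of a tertiary alcohol under weakly basic conditions; it removes the internal proton source on the α face, blocks vinylogous retro-aldol cleavage of C1–C10 in later basic steps and does not epimerise the γ-position C1.

**Step 7**
Reactants: 11 TES enone
Product: 13 3-(trimethylsilyloxy)-10α-(triethylsilyloxy)-1αH,5βH-guaia-3,11-diene, via lithium enolate 12 (not isolated)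
Conditions: Li, NH3(l)/THF, t-BuOH (1 equiv), −78 to −33 °C; isoprene; NH3 evaporated; TMSCl, Et3N, THF, −78 to 0 °C
Reagents that add atoms: chlorotrimethylsilane, C[Si](C)(C)Cl
Why: Dissolving-metal enone reduction with regiospecific enolate trapping (reductive silylation): the C5 carbanion should be protonated on the β face, because this gives the less strained trans-hydroazulene with C6 and C10 both pseudo-equatorial and because the pseudo-axial 10α-OTES group screens the α face of C5, while O-silylation of 12 fixes the C3=C4 enol regiochemistry and the isolated alkene and silyl ether are inert.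

**Step 8**
Reactants: 14 2,4,6-trimethoxybenzaldehyde; 15 isobutylmagnesium bromide
Product: 16 (±)-3-methyl-1-(2,4,6-trimethoxyphenyl)butan-1-ol
Conditions: THF/Et2O, 0 °C; aq NH4Cl
Reagents that add atoms: none
Why: Grignard addition to an aryl aldehyde; the racemic carbinol centre is of no consequence because it is ionised in step 10.

**Step 9**
Reactants: 16 benzylic alcohol
Product: 17 (±)-3-methyl-1-(2,4,6-trimethoxyphenyl)butyl acetate
Conditions: Ac2O, Et3N, DMAP (cat.), CH2Cl2, 0 °C; basic work-up, used without chromatography
Reagents that add atoms: acetic anhydride, CC(=O)OC(C)=O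
Why: DMAP-catalysed acetylation turns the hydroxyl group into a leaving group that ionises cleanly and leaves only a volatile silyl ester in the next step.

**Step 10**
Reactants: 13 TMS enol ether; 17 benzylic acetate
Product: 19 (1R,4S,5S,7R,10R,1′S)-4-[3-methyl-1-(2,4,6-trimethoxyphenyl)butyl]-10-(triethylsilyloxy)guai-11-en-3-one, via benzylic cation 18 (not isolated)
Conditions: TMSOTf (10–20 mol %), CH2Cl2, −78 to −40 °C; aq NaHCO3
Reagents that add atoms: none
Why: Lewis-acid-catalysed SN1 α-alkylation of a silyl enol ether by a donor-stabilised benzylic cation (Mukaiyama-type alkylation): C4 should be attacked on its β face, trans to the C5–C6 bond as in alkylations of 3-substituted cyclopentanone enolates, and C1′ should follow from an open transition state with the aryl group antiperiplanar to C3 (away from OSiMe3), H-1′ over the five-membered ring and the isobutyl group next to the C4 methyl, which corresponds to (1′S).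

**Step 11**
Reactants: 19 ketone
Product: 20 3β-alcohol of 19
Conditions: LiAlH4, THF, 0 °C; Rochelle salt work-up
Reagents that add atoms: none
Why: Hydride reduction of a hindered cyclopentanone, expected from the α face opposite the large C4 side chain; the new centre is removed two steps later.

**Step 12**
Reactants: 20 alcohol
Product: 21 O-(guaian-3β-yl) S-methyl xanthate of 20
Conditions: NaH, THF, 0 °C; CS2; MeI, rt
Reagents that add atoms: carbon disulfide, S=C=S; iodomethane, CI
Why: Xanthate formation from the only free hydroxyl group; the small electrophile CS2 tolerates the neopentyl-type environment and the tertiary oxygen is masked as its TES ether.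

**Step 13**
Reactants: 21 xanthate
Product: 22 4β-[(1R)-3-methyl-1-(2,4,6-trimethoxyphenyl)butyl]-10α-(triethylsilyloxy)-1αH,5βH-guai-11-ene
Conditions: Bu3SnH (excess, ca. 1 M), Et3B (cat.), air, toluene, rt
Reagents that add atoms: none
Why: Barton–McCombie deoxygenation, run at room temperature and at high stannane concentration so that hydrogen transfer to the secondary C3 radical outruns any β-scission of the C4–C1′ bond; the remote isopropenyl group does not take part and no stereocentre is touched.

**Step 14**
Reactants: 22 trimethoxyarene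
Product: 24 3,5-diformyl-2,4,6-trimethoxyphenyl TES ether, via lithium amino alkoxide 23 (not isolated)
Conditions: n-BuLi, THF, 0 °C; DMF, −78 to 0 °C; n-BuLi, 0 °C; DMF, −78 to 0 °C; cold dilute HCl to pH 5
Reagents that add atoms: N,N-dimethylformamide, CN(C)C=O
Why: Directed ortho-lithiation and formylation: each ring hydrogen lies between two methoxy groups and should be removed far faster than an allylic hydrogen, and the DMF adduct 23 persists as an α-amino alkoxide, that is an aldehyde protected in situ, so that the second lithiation and formylation can follow in the same flask.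

**Step 15**
Reactants: 24 TES ether dialdehyde
Product: 25 tri-O-methyl ether of the target (free 10α-OH)
Conditions: TBAF, THF, rt to 45 °C
Reagents that add atoms: none
Why: Fluoride-induced desilylation of the tertiary TES ether; the non-enolisable aldehydes, the aryl ethers and the alkene are inert to fluoride.

**Step 16**
Reactants: 25 tri-O-methyl ether
Product: 26 target CNP0594576.1
Conditions: p-TolSLi (excess, from p-TolSH and n-BuLi), HMPA–toluene, 110–130 °C; then cold 1 M HCl
Reagents that add atoms: none
Why: SN2 O-demethylation of aryl methyl ethers by a soft thiolate in a dipolar aprotic medium, each methoxy group being activated by at least one ortho formyl group; the non-acidic conditions spare the tertiary alcohol and the isopropenyl group and touch no stereocentre.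

**Compound list**
1 | (+)-dihydrocarvone, (2R,5R)-2-methyl-5-(prop-1-en-2-yl)cyclohexan-1-one | C=C(C)[C@@H]1CC[C@@H](C)C(=O)C1 | starting material
2 | (R)-1-phenylethylamine | C[C@@H](N)c1ccccc1 | starting material
3 | (R)-1-phenylethyl ketimine of 1 | C=C(C)[C@@H]1CC[C@@H](C)C(=N[C@H](C)c2ccccc2)C1 | intermediate
4 | ethyl vinyl ketone (pent-1-en-3-one) | C=CC(=O)CC | starting material
5 | Michael adduct imine (not isolated) | C=C(C)[C@@H]1CC[C@@](C)(CCC(=O)CC)C(=N[C@H](C)c2ccccc2)C1 | intermediate
6 | (2S,5R)-2-methyl-2-(3-oxopentyl)-5-(prop-1-en-2-yl)cyclohexan-1-one | C=C(C)[C@@H]1CC[C@@](C)(CCC(=O)CC)C(=O)C1 | intermediate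
7 | (+)-α-cyperone, (4aS,7R)-eudesma-4,11-dien-3-one | C=C(C)[C@@H]1CC[C@@]2(C)CCC(=O)C(C)=C2C1 | intermediate
8 | eudesma-1,4,11-trien-3-one | C=C(C)[C@@H]1CC[C@@]2(C)C=CC(=O)C(C)=C2C1 | intermediate
9 | cyclopropyl oxyallyl zwitterion, C1–C5 bridged (not isolated) | C=C(C)[C@@H]1CC[C@@]2(C)[C@@H]3C=C([O-])[C+](C)[C@]23C1 | intermediate
10 | (1R,7R,10R)-10-hydroxyguaia-4,11-dien-3-one | C=C(C)[C@@H]1CC[C@@](C)(O)[C@@H]2CC(=O)C(C)=C2C1 | intermediate
11 | 10α-(triethylsilyloxy)guaia-4,11-dien-3-one | C=C(C)[C@@H]1CC[C@@](C)(O[Si](CC)(CC)CC)[C@@H]2CC(=O)C(C)=C2C1 | intermediate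
12 | lithium C3=C4 enolate, 5β-H (not isolated) | C=C(C)[C@@H]1CC[C@@](C)(O[Si](CC)(CC)CC)[C@@H]2CC([O-])=C(C)[C@H]2C1.[Li+] | intermediate
13 | 3-(trimethylsilyloxy)-10α-(triethylsilyloxy)-1αH,5βH-guaia-3,11-diene | C=C(C)[C@@H]1CC[C@@](C)(O[Si](CC)(CC)CC)[C@@H]2CC(O[Si](C)(C)C)=C(C)[C@H]2C1 | intermediate
14 | 2,4,6-trimethoxybenzaldehyde | COc1cc(OC)c(C=O)c(OC)c1 | starting material
15 | isobutylmagnesium bromide | CC(C)C[Mg]Br | starting material
16 | (±)-3-methyl-1-(2,4,6-trimethoxyphenyl)butan-1-ol | CC(C)CC(O)c1c(OC)cc(OC)cc1OC | intermediate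
17 | (±)-3-methyl-1-(2,4,6-trimethoxyphenyl)butyl acetate | CC(C)CC(OC(C)=O)c1c(OC)cc(OC)cc1OC | intermediate
18 | 3-methyl-1-(2,4,6-trimethoxyphenyl)butyl cation, triflate ion pair (not isolated) | CC(C)C[CH+]c1c(OC)cc(OC)cc1OC.[O-]S(=O)(=O)C(F)(F)F | intermediate
19 | C4-alkylated ketone (4α-CH3, 4β-side chain, 1′S) | C=C(C)[C@@H]1CC[C@@](C)(O[Si](CC)(CC)CC)[C@@H]2CC(=O)[C@](C)([C@@H](CC(C)C)c3c(OC)cc(OC)cc3OC)[C@H]2C1 | intermediate
20 | 3β-alcohol | C=C(C)[C@@H]1CC[C@@](C)(O[Si](CC)(CC)CC)[C@@H]2C[C@H](O)[C@](C)([C@@H](CC(C)C)c3c(OC)cc(OC)cc3OC)[C@H]2C1 | intermediate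
21 | 3β-O-(methylsulfanyl)thiocarbonyl derivative (xanthate) | C=C(C)[C@@H]1CC[C@@](C)(O[Si](CC)(CC)CC)[C@@H]2C[C@H](OC(=S)SC)[C@](C)([C@@H](CC(C)C)c3c(OC)cc(OC)cc3OC)[C@H]2C1 | intermediate
22 | C3-deoxygenated trimethoxyarene | C=C(C)[C@@H]1CC[C@@](C)(O[Si](CC)(CC)CC)[C@@H]2CC[C@](C)([C@@H](CC(C)C)c3c(OC)cc(OC)cc3OC)[C@H]2C1 | intermediate
23 | lithium α-(dimethylamino)alkoxide of the monoaldehyde (not isolated) | C=C(C)[C@@H]1CC[C@@](C)(O[Si](CC)(CC)CC)[C@@H]2CC[C@](C)([C@@H](CC(C)C)c3c(OC)cc(OC)c(C([O-])N(C)C)c3OC)[C@H]2C1.[Li+] | intermediate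
24 | dialdehyde, TES ether | C=C(C)[C@@H]1CC[C@@](C)(O[Si](CC)(CC)CC)[C@@H]2CC[C@](C)([C@@H](CC(C)C)c3c(OC)c(C=O)c(OC)c(C=O)c3OC)[C@H]2C1 | intermediate
25 | tri-O-methyl ether of the target | C=C(C)[C@@H]1CC[C@@](C)(O)[C@@H]2CC[C@](C)([C@@H](CC(C)C)c3c(OC)c(C=O)c(OC)c(C=O)c3OC)[C@H]2C1 | intermediate
26 | CNP0594576.1 | C=C(C)[C@@H]1CC[C@@](C)(O)[C@@H]2CC[C@](C)([C@@H](CC(C)C)c3c(O)c(C=O)c(O)c(C=O)c3O)[C@H]2C1 | target

**Step count**
Total step count: 16.
Longest linear sequence: 14 (steps 1–7 and 10–16).

**Steps most likely to fail**

Step 10.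
- Risk: the two faces of the planar cation may be poorly discriminated, which would give epimers at C1′. The cation may lose a proton to give the styrene. Protodesilylation of the hindered enol silane may outrun C–C bond formation.
- Fallback basis: the fallback replaces substrate control at C1′ by the stereospecific, net-retentive substitution of tricarbonylchromium-complexed benzylic acetates. It sets out from 16 and 13 and comes back at 19.
- Fallback route: alcohol 16 is oxidised (MnO2, CH2Cl2) to 3-methyl-1-(2,4,6-trimethoxyphenyl)butan-1-one F1. Corey–Bakshi–Shibata reduction ((R)-Me-oxazaborolidine, BH3·SMe2) should give (S)-3-methyl-1-(2,4,6-trimethoxyphenyl)butan-1-ol F2. Arene exchange with (η6-naphthalene)Cr(CO)3 (THF, 60 °C) gives the tricarbonylchromium complex of the (S)-alcohol F3, a single compound because the arene substitution pattern is symmetric. Acetylation (Ac2O, pyridine) gives the complexed (S)-acetate F4. Ionisation (BF3·OEt2, CH2Cl2, −78 °C) occurs anti to the metal and gives a configurationally stable cation. Enol silane 13 should attack it again anti to the metal, with overall retention, to give the complexed ketone F5. Air and light in Et2O remove the metal and give 19.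

Step 7.
- Risk: the C5 carbanion may be protonated on the α face, which would give the cis ring fusion. The ketone may be over-reduced. The enolate may equilibrate before silylation.
- Fallback basis: the fallback delivers H-5 by a suprafacial sigmatropic event instead of an external proton. It sets out from 11 and comes back at 13.
- Fallback route: TsNHNH2 (EtOH, PPTS cat.) gives the enone tosylhydrazone F6. Catecholborane (CHCl3, −10 °C), then NaOAc·3H2O at reflux, should add hydride to C3 from the open α face. The 3β-allylic diazene then hands its hydrogen to the β face of C5 by retro-ene loss of N2, giving 10α-(triethylsilyloxy)-1αH,5βH-guaia-3,11-diene F7. mCPBA (1 equiv, NaHCO3, CH2Cl2, −20 °C) should select the trisubstituted ring alkene and give the 3β,4β-epoxide F8. Meinwald rearrangement (BF3·OEt2 cat., CH2Cl2, −78 °C, hydride shift from C3 to C4) gives the saturated 4-methyl-3-ketone F9. Thermodynamic silylation (TMSCl, NaI, Et3N, MeCN) gives the more substituted enol silane 13.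

Step 13.
- Risk: the C3 radical may undergo β-scission at the crowded C4–C1′ bond, releasing the stabilised benzylic radical before hydrogen transfer.
- Fallback basis: the fallback avoids a free C3 radical. It sets out from 19, bypasses 20 and 21, and comes back at 22.
- Fallback route: TsNHNH2 (EtOH, PPTS cat., reflux) gives the tosylhydrazone of the coupled ketone F10. Hydride reduction (catecholborane, CHCl3, 0 °C; then NaOAc·3H2O, reflux) leads through loss of sulfinate and N2 from the alkyl diazene to 22.

**Further compounds**
F1 | step 10 | 3-methyl-1-(2,4,6-trimethoxyphenyl)butan-1-one | CC(C)CC(=O)c1c(OC)cc(OC)cc1OC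
F2 | step 10 | (S)-3-methyl-1-(2,4,6-trimethoxyphenyl)butan-1-ol | O[C@@H](CC(C)C)c1c(OC)cc(OC)cc1OC
F3 | step 10 | tricarbonylchromium complex of the (S)-alcohol | O[C@@H](CC(C)C)c1c(OC)cc(OC)cc1OC.[Cr].[C-]#[O+].[C-]#[O+].[C-]#[O+]
F4 | step 10 | complexed (S)-acetate | CC(=O)O[C@@H](CC(C)C)c1c(OC)cc(OC)cc1OC.[Cr].[C-]#[O+].[C-]#[O+].[C-]#[O+]
F5 | step 10 | complexed ketone | C=C(C)[C@@H]1CC[C@@](C)(O[Si](CC)(CC)CC)[C@@H]2CC(=O)[C@](C)([C@@H](CC(C)C)c3c(OC)cc(OC)cc3OC)[C@H]2C1.[Cr].[C-]#[O+].[C-]#[O+].[C-]#[O+]
F6 | step 7 | enone tosylhydrazone | C=C(C)[C@@H]1CC[C@@](C)(O[Si](CC)(CC)CC)[C@@H]2CC(=NNS(=O)(=O)c3ccc(C)cc3)C(C)=C2C1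
F7 | step 7 | 10α-(triethylsilyloxy)-1αH,5βH-guaia-3,11-diene | C=C(C)[C@@H]1CC[C@@](C)(O[Si](CC)(CC)CC)[C@@H]2CC=C(C)[C@H]2C1
F8 | step 7 | 3β,4β-epoxide | C=C(C)[C@@H]1CC[C@@](C)(O[Si](CC)(CC)CC)[C@@H]2C[C@@H]3O[C@]3(C)[C@H]2C1
F9 | step 7 | saturated 4-methyl-3-ketone | C=C(C)[C@@H]1CC[C@@](C)(O[Si](CC)(CC)CC)[C@@H]2CC(=O)[C@H](C)[C@H]2C1
F10 | step 13 | tosylhydrazone of the coupled ketone | C=C(C)[C@@H]1CC[C@@](C)(O[Si](CC)(CC)CC)[C@@H]2CC(=NNS(=O)(=O)c3ccc(C)cc3)[C@](C)([C@@H](CC(C)C)c3c(OC)cc(OC)cc3OC)[C@H]2C1
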